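**Plan**

1. Retrosynthetic cuts, in order: the C5–H and C6–H bonds (hydrogenation of a C5=C6 alkene); the C5–octyl bond (cross-coupling of an enol triflate, which leads back to a C5 ketone); then C6–C7 and C8–C8a together (methyl vinyl ether is taken out of ring B); then the acyl–ring bond, the C–I bond and the N-for-O exchange of O-methylmaltol.
2. The event rests on ring A (the pyridone): C8a is its only unsubstituted carbon and is the β-carbon of the enaminone N1–C8a=C4a–C4=O. With C5 held as a ketone, C6 is an electrophilic α-keto radical, the vinyl ether turns it into a nucleophilic α-methoxy radical at C8, and C8a is a doubly activated acceptor, so one radical (4+2) annulation closes ring B and brings in the C8 methoxy group.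
3. Forward order: ring A from the pyranone, chloroacetyl chain on the carbon that becomes C4a, ring B by a photoenzymatic annulation with a flavin-dependent ene-reductase, then the octyl chain on C5 through the enol triflate, then saturation of C5=C6.
4. Stereochemistry: C8 (R) from the enzyme active site in the annulation; C5 (S) from hydrogenation of C5=C6 on the face opposite the pseudoaxial C8 methoxy group, which gives the cis isomer.
5. The C5 ketone is the temporary activating group; it is consumed when the octyl chain is joined.

Key step: step 4

Assumption: 3-methoxy-2-methyl-4H-pyran-4-one (O-methylmaltol) is bought (it is otherwise one O-methylation from maltol), and the ene-reductase variant for step 4 is picked from a panel of old-yellow-enzyme-type enzymes by screening for the R product.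

**Route**

Step 1
Reactants: 1 3-methoxy-2-methyl-4H-pyran-4-one; 2 O-methylhydroxylamine hydrochloride
Product: 3 1,3-dimethoxy-2-methylpyridin-4(1H)-one
Conditions: 2 (3 equiv), NaOAc (3 equiv), EtOH/H2O 1:1, 90 °C, sealed tube
Reagents that add atoms: none
Why: Conjugate addition of the alkoxyamine at C6 of the pyranone, ring opening and reclosure through nitrogen with loss of water (the usual pyranone-to-pyridinone exchange, which runs with hydroxylamines as with amines) should replace the ring oxygen by N–OMe and leave the C3 methyl ether untouched.

Step 2
Reactants: 3 1,3-dimethoxy-2-methylpyridin-4(1H)-one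
Product: 4 5-iodo-1,3-dimethoxy-2-methylpyridin-4(1H)-one
Conditions: N-iodosuccinimide (1.1 equiv), CF3CO2H (10 mol %), MeCN, 23 °C
Reagents that add atoms: N-iodosuccinimide, O=C1CCC(=O)N1I
Why: Electrophilic aromatic iodination should go to C5, the only nucleophilic CH of the ring (β to nitrogen and α to the carbonyl of the enaminone), while C6 is electron-poor and C2 and C3 are substituted.

Step 3
Reactants: 4 5-iodo-1,3-dimethoxy-2-methylpyridin-4(1H)-one; 5 2-chloro-N-methoxy-N-methylacetamide
Product: 7 5-(2-chloroacetyl)-1,3-dimethoxy-2-methylpyridin-4(1H)-one, via heteroarylmagnesium chloride 6 (not isolated)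
Conditions: iPrMgCl·LiCl (1.1 equiv), THF, −40 °C, 30 min; then 5 (1.3 equiv), −40 to 0 °C; aq NH4Cl
Reagents that add atoms: none
Why: Iodine–magnesium exchange at low temperature should give the C5 magnesium species without attack on the vinylogous amide carbonyl, and its acylation by the chloro Weinreb amide stops at the ketone through the chelated tetrahedral adduct (Weinreb ketone synthesis).

Step 4
Reactants: 7 5-(2-chloroacetyl)-1,3-dimethoxy-2-methylpyridin-4(1H)-one; 8 methyl vinyl ether
Product: 9 (8R)-1,3,8-trimethoxy-2-methyl-7,8-dihydroquinoline-4,5(1H,6H)-dione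
Conditions: flavin-dependent ene-reductase of the old yellow enzyme family (screened variant, 1–2 mol %), NADP+ (1 mol %), glucose dehydrogenase, glucose, 8 (10 equiv, charged cold), K2HPO4/KH2PO4 buffer pH 8.0 with 10% DMSO, cyan LEDs (about 495 nm), 25 °C, sealed vial under N2
Reagents that add atoms: none
Why: Proposed new method: the reduced flavin of the ene-reductase, whose active-site hydrogen-bond donors bind the C5 carbonyl of 7 as they bind an enone, forms a charge-transfer complex with the chloroketone that on irradiation passes on one electron, and loss of chloride leaves the electrophilic α-keto radical at C6 (product numbering), which adds to the CH2 end of methyl vinyl ether (C6–C7) to give the nucleophilic α-methoxy radical at C8. That radical closes ring B by 6-endo-trig attack on C8a (C8–C8a), the only unsubstituted ring carbon and the β-carbon of the enaminone N1–C8a=C4a–C4=O, here activated a second time by the C5 ketone, and the resulting C4a radical, stabilised by both carbonyl groups, gives the C8a hydrogen (as H atom or as proton plus electron) back to the flavin semiquinone, which restores the pyridone and the reduced flavin, so that the reaction is redox-neutral and sets free only HCl. The closest known reaction types are the photoenzymatic intermolecular hydroalkylation of alkenes by α-halo carbonyl compounds and the redox-neutral radical cyclisation onto arenes, both with flavin-dependent ene-reductases, and, as racemic small-molecule counterpart, the xanthate-transfer addition of aroylmethyl radicals to vinyl esters followed by peroxide-mediated closure to 4-acyloxy-1-tetralones. The C8 stereocentre arises in the C8–C8a bond formation, and the protein pocket around the bound ketone decides which face of the C8 radical meets C8a, the variant being chosen for R. The step needs addition at the unsubstituted alkene carbon (favoured sterically and by the oxygen-stabilised radical that results) and a ring closure that outruns hydrogen-atom or electron transfer between the C8 radical and the flavin, which the polarity match of the electron-rich radical with the doubly activated C8a in a six-membered transition state should secure.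

Step 5
Reactants: 9 (8R)-1,3,8-trimethoxy-2-methyl-7,8-dihydroquinoline-4,5(1H,6H)-dione
Product: 11 (8R)-1,3,8-trimethoxy-2-methyl-4-oxo-1,4,7,8-tetrahydroquinolin-5-yl trifluoromethanesulfonate, via potassium enolate 10 (not isolated)
Conditions: KN(SiMe3)2 (1.0 equiv), THF, −78 °C, 20 min; then PhNTf2 (1.1 equiv), −78 to −20 °C; work-up without acid, Et3N-deactivated silica
Reagents that add atoms: N-phenyl-bis(trifluoromethanesulfonimide), O=S(=O)(N(c1ccccc1)S(=O)(=O)C(F)(F)F)C(F)(F)F
Why: Kinetic deprotonation at C6, the only α-position of the C5 ketone, and O-sulfonylation of the enolate (standard enol triflate formation) should give the alkenyl triflate, with low temperature and one equivalent of base meant to leave C8–H untouched.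

Step 6
Reactants: 11 (8R)-1,3,8-trimethoxy-2-methyl-4-oxo-1,4,7,8-tetrahydroquinolin-5-yl trifluoromethanesulfonate; 12 n-octylzinc bromide
Product: 13 (8R)-1,3,8-trimethoxy-2-methyl-5-octyl-7,8-dihydroquinolin-4(1H)-one
Conditions: 12 (1.5 equiv, 0.5 M in THF), Pd(dppf)Cl2 (5 mol %), THF, 40 °C
Reagents that add atoms: none
Why: Negishi coupling of an alkenyl triflate with a primary alkylzinc halide should join the chain at C5, the bidentate dppf ligand favouring reductive elimination over β-hydride elimination and the neutral medium sparing the C8 ether and the N–OMe group.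

Step 7
Reactants: 13 (8R)-1,3,8-trimethoxy-2-methyl-5-octyl-7,8-dihydroquinolin-4(1H)-one
Product: 14 Waltherione K, (5S,8R)-1,3,8-trimethoxy-2-methyl-5-octyl-5,6,7,8-tetrahydroquinolin-4(1H)-one
Conditions: H2 (1 atm), Rh on Al2O3 (5%), EtOAc, 23 °C, stopped after one equivalent of H2
Reagents that add atoms: none
Why: Heterogeneous syn-hydrogenation of the C5=C6 bond should take place on the face opposite the C8 methoxy group, which sits pseudoaxial to avoid the peri N–OMe group and shields its own face, so that the octyl chain ends cis to the methoxy group (5S), as in cis-selective hydrogenations of 1,4-disubstituted 1,2-dihydronaphthalenes, while Rh in place of Pd limits double-bond migration and C–O or N–O hydrogenolysis.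

**Compound list**

1 | 3-methoxy-2-methyl-4H-pyran-4-one (O-methylmaltol) | COc1c(C)occc1=O | starting material
2 | O-methylhydroxylamine hydrochloride | CON.Cl | starting material
3 | 1,3-dimethoxy-2-methylpyridin-4(1H)-one | COc1c(C)n(OC)ccc1=O | intermediate
4 | 5-iodo-1,3-dimethoxy-2-methylpyridin-4(1H)-one | COc1c(C)n(OC)cc(I)c1=O | intermediate
5 | 2-chloro-N-methoxy-N-methylacetamide | CON(C)C(=O)CCl | starting material
6 | (1,5-dimethoxy-6-methyl-4-oxo-1,4-dihydropyridin-3-yl)magnesium chloride, LiCl complex | COc1c(C)n(OC)cc([Mg]Cl)c1=O.[Li+].[Cl-] | intermediate (not isolated)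
7 | 5-(2-chloroacetyl)-1,3-dimethoxy-2-methylpyridin-4(1H)-one | COc1c(C)n(OC)cc(C(=O)CCl)c1=O | intermediate
8 | methyl vinyl ether (methoxyethene) | COC=C | starting material
9 | (8R)-1,3,8-trimethoxy-2-methyl-7,8-dihydroquinoline-4,5(1H,6H)-dione | O=C1CC[C@@H](OC)c2c1c(=O)c(OC)c(C)n2OC | intermediate
10 | potassium (8R)-1,3,8-trimethoxy-2-methyl-4-oxo-1,4,7,8-tetrahydroquinolin-5-olate | [K+].[O-]C1=CC[C@@H](OC)c2c1c(=O)c(OC)c(C)n2OC | intermediate (not isolated)
11 | (8R)-1,3,8-trimethoxy-2-methyl-4-oxo-1,4,7,8-tetrahydroquinolin-5-yl trifluoromethanesulfonate | O=S(=O)(OC1=CC[C@@H](OC)c2c1c(=O)c(OC)c(C)n2OC)C(F)(F)F | intermediate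
12 | n-octylzinc bromide | CCCCCCCC[Zn]Br | starting material
13 | (8R)-1,3,8-trimethoxy-2-methyl-5-octyl-7,8-dihydroquinolin-4(1H)-one | CCCCCCCCC1=CC[C@@H](OC)c2c1c(=O)c(OC)c(C)n2OC | intermediate
14 | Waltherione K, (5S,8R)-1,3,8-trimethoxy-2-methyl-5-octyl-5,6,7,8-tetrahydroquinolin-4(1H)-one | CCCCCCCC[C@H]1CC[C@@H](OC)c2c1c(=O)c(OC)c(C)n2OC | target

**Count and risks**

Total step count: 7. Longest linear sequence: 7 steps (1 to 14).

Steps most likely to fail:

1. Step 4. The C6 or the C8 radical may be quenched by hydrogen-atom transfer from the flavin semiquinone before ring B closes (dechlorination or open-chain hydroalkylation). The electron-rich C8 radical may also be oxidised to the oxocarbenium ion and hydrolysed, or the pocket may give poor facial control at C8. The fallback uses known chemistry, sets out from 7 and comes back at 9. Displacement of chloride in 7 by KSC(S)OEt (acetone, 0 °C) should give the xanthate S-[2-(1,5-dimethoxy-6-methyl-4-oxo-1,4-dihydropyridin-3-yl)-2-oxoethyl] O-ethyl carbonodithioate F1. Radical-chain xanthate transfer to vinyl acetate (dilauroyl peroxide in small portions, EtOAc, reflux) should give the adduct rac-4-(1,5-dimethoxy-6-methyl-4-oxo-1,4-dihydropyridin-3-yl)-1-[(ethoxycarbonothioyl)sulfanyl]-4-oxobutyl acetate F2. A stoichiometric amount of dilauroyl peroxide (1,2-dichloroethane, reflux) should then close ring B onto C8a, as in the tetralone synthesis from aroylmethyl xanthates and vinyl esters, to give rac-1,3-dimethoxy-2-methyl-4,5-dioxo-1,4,5,6,7,8-hexahydroquinolin-8-yl acetate F3. Kinetic resolution by hydrolysis with immobilised Candida antarctica lipase B (phosphate buffer pH 7/MTBE, 30 °C), which is expected to take the R ester of such 1-arylalkyl acetates, should give (8R)-8-hydroxy-1,3-dimethoxy-2-methyl-7,8-dihydroquinoline-4,5(1H,6H)-dione F4 beside unreacted S acetate, so at most half of the material is carried on. Methylation of F4 with MeI and Ag2O (CH2Cl2, 23 °C) should give 9.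

2. Step 7. Poor facial selectivity (reaction through the conformer with a pseudoequatorial methoxy group, or double-bond migration on the metal before hydrogen delivery) would lead to the trans isomer. The fallback replaces substrate control by catalyst control, sets out from 13 and comes back at 14. Homogeneous asymmetric hydrogenation with a cationic iridium complex of a chiral phosphine–oxazoline ligand, [Ir(cod)(tBu-PHOX)]B(C6H3(CF3)2)4 (H2 50 bar, CH2Cl2, 23 °C), should set C5 from the ligand, and the ligand enantiomer that is matched to 5S is used. No new compound is made.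

3. Step 5. Deprotonation at C8 (the vinylogous γ-position of both carbonyl groups) in competition with C6 would erode the C8 configuration, and loss of methanol from the dienyl triflate (or later from 13) would aromatise ring B. The fallback avoids strong base and both dihydro compounds, sets out from 9 and comes back at 14. Addition of n-C8H17MgBr premixed with anhydrous CeCl3 (THF, −78 °C; a weakly basic organocerium reagent) to the C5 ketone should give the tertiary alcohol (8R)-5-hydroxy-1,3,8-trimethoxy-2-methyl-5-octyl-5,6,7,8-tetrahydroquinolin-4(1H)-one F5 as a mixture of C5 epimers. Ionic hydrogenation (Et3SiH, CF3CO2H, CH2Cl2, −40 to 0 °C) should then ionise C5 to the cation stabilised by the enaminone nitrogen, and hydride delivery anti to the pseudoaxial C8 methoxy group should give 14.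

**Further compounds**

F1 | step 4 | S-[2-(1,5-dimethoxy-6-methyl-4-oxo-1,4-dihydropyridin-3-yl)-2-oxoethyl] O-ethyl carbonodithioate | CCOC(=S)SCC(=O)c1cn(OC)c(C)c(OC)c1=O
F2 | step 4 | rac-4-(1,5-dimethoxy-6-methyl-4-oxo-1,4-dihydropyridin-3-yl)-1-[(ethoxycarbonothioyl)sulfanyl]-4-oxobutyl acetate | CCOC(=S)SC(CCC(=O)c1cn(OC)c(C)c(OC)c1=O)OC(C)=O
F3 | step 4 | rac-1,3-dimethoxy-2-methyl-4,5-dioxo-1,4,5,6,7,8-hexahydroquinolin-8-yl acetate | CC(=O)OC1CCC(=O)c2c1n(OC)c(C)c(OC)c2=O
F4 | step 4 | (8R)-8-hydroxy-1,3-dimethoxy-2-methyl-7,8-dihydroquinoline-4,5(1H,6H)-dione | O=C1CC[C@@H](O)c2c1c(=O)c(OC)c(C)n2OC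
F5 | step 5 | (8R)-5-hydroxy-1,3,8-trimethoxy-2-methyl-5-octyl-5,6,7,8-tetrahydroquinolin-4(1H)-one (both C5 epimers) | CCCCCCCCC1(O)CC[C@@H](OC)c2c1c(=O)c(OC)c(C)n2OC
F0 | step 7 | none | none
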